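The ten-membered carbocycle (C1–C10) is opened at C4=C5. Because C15 sits on C4, this alkene is a 2-alkylacrylate whose E geometry (C6 trans to C15) equals the ring-cis arrangement of C3 and C6. An intramolecular Horner–Wadsworth–Emmons reaction of a C4 phosphonoacetate with a C5 aldehyde therefore closes the ring, sets the alkene geometry and delivers C15 as an ester in one operation. The precursor is a trans γ-lactone (C12 to O–C8) bearing on C7 the C6 triethylsilyloxy C5 aldehyde and on C8 the E-C1=C10 chain ending in the allyl phosphonoacetate; its three stereocentres come from an Evans syn succinate aldol and a Felkin dithiane addition.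

Key step: step 12

Remark (numbering): ring carbons C1–C10 with C1=C10 (methyl C14 on C10) and C4=C5 (C15 on C4); C6 is the acyloxy carbon, C7/C8 the ring fusion, C11/C12 the lactone carbons, C13 the exocyclic methylene. Macrocycles are named as germacranolides; "13-nor" marks lactones still lacking C13.
Remark (aldol sense): a trans C7/C8 lactone arises only from the syn aldol adduct (the anti adduct would close to the cis lactone), so the boron-mediated syn aldol with the (R)-benzyl auxiliary is used; it gives 7R,8S.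
Remark (alkene): the C1=C10 bond is made by alkyne carboalumination because its syn addition fixes the E geometry completely.
Assumption: every compound marked "starting material" in the list is purchased.

Step 1
Reactants: 1 tert-butyl(but-3-yn-1-yloxy)dimethylsilane; 2 ethylene oxide
Product: 5 (E)-6-(tert-butyldimethylsilyloxy)-4-methylhex-3-en-1-ol, via alkenylalane 3 (not isolated), via lithium alanate 4 (not isolated)
Conditions: Me3Al, Cp2ZrCl2 (cat.), CH2Cl2, 0 °C to rt; evaporate; n-BuLi, THF/hexane, −78 °C; 2, −78 °C to rt; aqueous work-up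
Reagents that add atoms: trimethylaluminium, C[Al](C)C
Why: Negishi carboalumination adds CH3 and Al syn across the alkyne with Al on the terminal carbon, and the derived alanate opens the epoxide with retention at the alkenyl carbon, so C9 and C2 end up trans (E) across C10=C1.

Step 2
Reactants: 5 (E)-6-(tert-butyldimethylsilyloxy)-4-methylhex-3-en-1-ol
Product: 6 (E)-tert-butyl[(6-chloro-3-methylhex-3-en-1-yl)oxy]dimethylsilane
Conditions: PPh3, N-chlorosuccinimide, CH2Cl2, 0 °C to rt
Reagents that add atoms: N-chlorosuccinimide, O=C1CCC(=O)N1Cl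
Why: Appel-type chlorination through the alkoxyphosphonium salt converts the unhindered primary alcohol into the chloride by SN2 under neutral conditions that leave the silyl ether and the alkene untouched.

Step 3
Reactants: 6 (E)-tert-butyl[(6-chloro-3-methylhex-3-en-1-yl)oxy]dimethylsilane
Product: 7 (E)-6-chloro-3-methylhex-3-en-1-ol
Conditions: p-TsOH·H2O (cat.), MeOH, rt
Reagents that add atoms: none
Why: Acid-catalysed methanolysis of a primary tert-butyldimethylsilyl ether is a standard desilylation to which the alkyl chloride is inert.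

Step 4
Reactants: 7 (E)-6-chloro-3-methylhex-3-en-1-ol
Product: 8 (E)-6-chloro-3-methylhex-3-enal
Conditions: Dess–Martin periodinane, pyridine, CH2Cl2, 0 °C; used at once without chromatography
Reagents that add atoms: none
Why: Dess–Martin oxidation under buffered, non-basic conditions is the established way to reach β,γ-unsaturated aldehydes without migration of the double bond into conjugation.

Step 5
Reactants: 9 (R)-4-benzyloxazolidin-2-one; 10 methyl 4-chloro-4-oxobutanoate
Product: 12 methyl 4-[(R)-4-benzyl-2-oxooxazolidin-3-yl]-4-oxobutanoate, via lithium amide 11 (not isolated)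
Conditions: n-BuLi, THF, −78 °C; then 10, −78 to 0 °C
Reagents that add atoms: none
Why: N-Acylation of the lithiated oxazolidinone by the acid chloride is the standard preparation of Evans imides, and the methyl ester is not attacked at −78 °C.

Step 6
Reactants: 12 methyl 4-[(R)-4-benzyl-2-oxooxazolidin-3-yl]-4-oxobutanoate; 8 (E)-6-chloro-3-methylhex-3-enal
Product: 15 (R)-4-benzyl-3-{(2S,3R)-2-[(E)-5-chloro-2-methylpent-2-en-1-yl]-5-oxotetrahydrofuran-3-carbonyl}oxazolidin-2-one, via boron enolate 13 (not isolated), via aldol adduct 14 (not isolated)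
Conditions: Bu2BOTf, i-Pr2NEt, CH2Cl2, −78 to 0 °C; 8, −78 to 0 °C; pH 7 buffer, MeOH, H2O2, 0 °C; then p-TsOH (cat.), CH2Cl2, rt
Reagents that add atoms: none
Why: In this Evans syn aldol reaction the Z boron enolate of the imide (enolised in preference to the ester) adds through a Zimmerman–Traxler chair to the aldehyde face dictated by the (R)-benzyl auxiliary, which sets C7 (R) and C8 (S), and the syn γ-hydroxy ester then lactonises to the trans lactone.

Step 7
Reactants: 15 (R)-4-benzyl-3-{(2S,3R)-2-[(E)-5-chloro-2-methylpent-2-en-1-yl]-5-oxotetrahydrofuran-3-carbonyl}oxazolidin-2-one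
Product: 16 S-ethyl (2S,3R)-2-[(E)-5-chloro-2-methylpent-2-en-1-yl]-5-oxotetrahydrofuran-3-carbothioate
Conditions: EtSH, n-BuLi, THF, −20 °C
Reagents that add atoms: ethanethiol, CCS
Why: Thiolate transacylation at the exocyclic imide carbonyl releases the auxiliary and gives the thioester, the weakly basic thiolate leaving C7, the lactone and (at −20 °C) the alkyl chloride intact.

Step 8
Reactants: 16 S-ethyl (2S,3R)-2-[(E)-5-chloro-2-methylpent-2-en-1-yl]-5-oxotetrahydrofuran-3-carbothioate
Product: 17 (2S,3R)-2-[(E)-5-chloro-2-methylpent-2-en-1-yl]-5-oxotetrahydrofuran-3-carbaldehyde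
Conditions: Et3SiH, Pd/C (10%), acetone, rt
Reagents that add atoms: none
Why: Fukuyama reduction converts the thioester into the aldehyde under neutral conditions, so the epimerisable, elimination-prone β-formyl lactone never meets base.

Step 9
Reactants: 17 (2S,3R)-2-[(E)-5-chloro-2-methylpent-2-en-1-yl]-5-oxotetrahydrofuran-3-carbaldehyde; 18 1,3-dithiane
Product: 21 (4R,5S)-5-[(E)-5-chloro-2-methylpent-2-en-1-yl]-4-[(S)-(1,3-dithian-2-yl)(triethylsilyloxy)methyl]dihydrofuran-2(3H)-one, via lithiated dithiane 19 (not isolated), via lithium alkoxide 20 (not isolated)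
Conditions: 18, n-BuLi, THF, −30 °C; added to 17, THF, −78 °C; then Et3SiOTf, −78 to −40 °C
Reagents that add atoms: triethylsilyl trifluoromethanesulfonate, CC[Si](CC)(CC)OS(=O)(=O)C(F)(F)F
Why: Corey–Seebach addition of the bulky formyl anion equivalent is expected to follow the Felkin–Anh model, attack anti to the more substituted ring carbon C8 giving the C6 configuration of the target (S descriptor here), and silylation of the cold alkoxide prevents migration of the lactone onto the new oxygen.

Step 10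
Reactants: 21 (4R,5S)-5-[(E)-5-chloro-2-methylpent-2-en-1-yl]-4-[(S)-(1,3-dithian-2-yl)(triethylsilyloxy)methyl]dihydrofuran-2(3H)-one; 22 allyl 2-(diethoxyphosphoryl)acetate
Product: 25 allyl (E)-2-(diethoxyphosphoryl)-7-{(2S,3R)-3-[(S)-(1,3-dithian-2-yl)(triethylsilyloxy)methyl]-5-oxotetrahydrofuran-2-yl}-6-methylhept-5-enoate (C4 epimers), via sodium phosphonoacetate 23 (not isolated), via alkyl iodide 24 (not isolated)
Conditions: 22, NaH, DMF, 0 °C to rt; then 21, NaI, 60 °C
Reagents that add atoms: none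
Why: Finkelstein exchange followed by SN2 alkylation of the soft, weakly basic phosphonoacetate anion by the primary iodide is standard, and this stabilised anion does not attack the lactone, the silyl ether or the dithiane.

Step 11
Reactants: 25 allyl (E)-2-(diethoxyphosphoryl)-7-{(2S,3R)-3-[(S)-(1,3-dithian-2-yl)(triethylsilyloxy)methyl]-5-oxotetrahydrofuran-2-yl}-6-methylhept-5-enoate
Product: 26 allyl (E)-2-(diethoxyphosphoryl)-6-methyl-7-{(2S,3R)-5-oxo-3-[(S)-2-oxo-1-(triethylsilyloxy)ethyl]tetrahydrofuran-2-yl}hept-5-enoate (C4 epimers)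
Conditions: MeI, CaCO3, MeCN/H2O (9:1), 40 °C
Reagents that add atoms: water, O
Why: Alkylative dithiane hydrolysis (S-methylation, then hydrolysis of the sulfonium salt) under carbonate buffering unmasks the C5 aldehyde without acid, so the triethylsilyl ether and the C6 centre survive.

Step 12
Reactants: 26 allyl (E)-2-(diethoxyphosphoryl)-6-methyl-7-{(2S,3R)-5-oxo-3-[(S)-2-oxo-1-(triethylsilyloxy)ethyl]tetrahydrofuran-2-yl}hept-5-enoate
Product: 27 allyl (1(10)E,4E,6R,7R,8S)-6-(triethylsilyloxy)-13-norgermacra-1(10),4-dien-12,8-olid-15-oate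
Conditions: LiCl, DBU, MeCN, rt; 26 added by syringe pump to a final concentration of about 1 mM
Reagents that add atoms: none
Why: Lithium-chelated deprotonation of the C4 phosphonoacetate by DBU gives a stabilised carbanion that adds reversibly to the C5 aldehyde, and syn-elimination of lithium diethyl phosphate from the oxaphosphetane forms C4=C5. The closest precedent is the intramolecular Horner–Wadsworth–Emmons macrocyclisation under Masamune–Roush conditions, here at the demanding ten-membered ring size. The carbocycle closes by a 10-exo-trig addition to the aldehyde carbonyl, and the elimination then places the new double bond inside the ring. No stereocentre is created; the only new stereo-element is the alkene geometry, and the E-enoate normally delivered by 2-alkylphosphonoacetates (C6 trans to C15) is also the ring-cis arrangement of C3 and C6, the less strained one for a cyclodecadiene that already holds the E C1=C10 bond. The step needs chemoselectivity and cyclisation over oligomerisation: the mild base leaves the lactone and the C6 α-silyloxy aldehyde unepimerised, and high dilution together with the turn imposed by the trans lactone and the E alkene favours ring closure.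

Step 13
Reactants: 27 allyl (1(10)E,4E,6R,7R,8S)-6-(triethylsilyloxy)-13-norgermacra-1(10),4-dien-12,8-olid-15-oate
Product: 28 (1(10)E,4E,6R,7R,8S)-6-(triethylsilyloxy)-13-norgermacra-1(10),4-dien-12,8-olid-15-oic acid
Conditions: Pd(PPh3)4 (cat.), morpholine, THF, rt
Reagents that add atoms: none
Why: In this Tsuji–Trost deallylation zerovalent palladium ionises only the allyl ester and morpholine captures the allyl fragment, so the acid is freed under neutral conditions without touching the lactone or the allylic silyl ether.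

Step 14
Reactants: 28 (1(10)E,4E,6R,7R,8S)-6-(triethylsilyloxy)-13-norgermacra-1(10),4-dien-12,8-olid-15-oic acid
Product: 30 (1(10)E,4E,6R,7R,8S)-15-hydroxy-6-(triethylsilyloxy)-13-norgermacra-1(10),4-dien-12,8-olide, via mixed anhydride 29 (not isolated)
Conditions: i-BuOCOCl, N-methylmorpholine, THF, −15 °C; then NaBH4, H2O, −15 to 0 °C
Reagents that add atoms: none
Why: Borohydride reduction of a mixed carbonic anhydride reduces the activated acyl group in the 1,2-sense to the allylic alcohol, while the γ-lactone, an ordinary ester, is not attacked at 0 °C.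

Step 15
Reactants: 30 (1(10)E,4E,6R,7R,8S)-15-hydroxy-6-(triethylsilyloxy)-13-norgermacra-1(10),4-dien-12,8-olide
Product: 31 (1(10)E,4E,6R,7R,8S)-15-(tert-butyldiphenylsilyloxy)-6-(triethylsilyloxy)-13-norgermacra-1(10),4-dien-12,8-olide
Conditions: t-BuPh2SiCl, imidazole, DMF, 0 °C to rt
Reagents that add atoms: tert-butyl(chloro)diphenylsilane, CC(C)(C)[Si](Cl)(c1ccccc1)c1ccccc1
Why: Imidazole-promoted silylation of the primary allylic alcohol gives a silyl ether robust enough to outlast the later selective removal of the C6 triethylsilyl group.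

Step 16
Reactants: 31 (1(10)E,4E,6R,7R,8S)-15-(tert-butyldiphenylsilyloxy)-6-(triethylsilyloxy)-13-norgermacra-1(10),4-dien-12,8-olide
Product: 35 (1(10)E,4E,6R,7R,8S)-15-(tert-butyldiphenylsilyloxy)-6-(triethylsilyloxy)germacra-1(10),4,11(13)-trien-12,8-olide, via lithium enolate 32 (not isolated), via Mannich base 33 (not isolated), via ammonium iodide 34 (not isolated)
Conditions: LDA, THF, −78 °C; CH2=NMe2+ I−, −78 °C to rt; MeI, MeOH, rt; aq. NaHCO3, EtOAc, rt
Reagents that add atoms: N,N-dimethylmethyleneiminium iodide, C=[N+](C)C.[I-]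
Why: The Mannich reaction of the lactone enolate with Eschenmoser's salt, N-quaternisation and E1cB elimination of trimethylamine is the standard α-methylenation of γ-lactones, the enolate having no β-leaving group and C7 not being involved.

Step 17
Reactants: 35 (1(10)E,4E,6R,7R,8S)-15-(tert-butyldiphenylsilyloxy)-6-(triethylsilyloxy)germacra-1(10),4,11(13)-trien-12,8-olide
Product: 36 (1(10)E,4E,6R,7S,8S)-15-(tert-butyldiphenylsilyloxy)-6-hydroxygermacra-1(10),4,11(13)-trien-12,8-olide (7S by priority change only)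
Conditions: PPTS, MeOH/CH2Cl2, 0 °C
Reagents that add atoms: none
Why: Mild acid-catalysed methanolysis cleaves the secondary triethylsilyl ether far faster than the tert-butyldiphenylsilyl ether, and the non-basic medium avoids migration of the lactone to the free C6 hydroxyl.

Step 18
Reactants: 37 (tert-butyldimethylsilyloxy)acetaldehyde; 38 ethyl 2-(triphenylphosphoranylidene)propanoate
Product: 39 ethyl (E)-4-(tert-butyldimethylsilyloxy)-2-methylbut-2-enoate
Conditions: CH2Cl2, rt
Reagents that add atoms: none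
Why: The Wittig reaction of a stabilised α-branched ylide gives the E-trisubstituted enoate, which is the geometry of the 4-hydroxytiglate side chain.

Step 19
Reactants: 39 ethyl (E)-4-(tert-butyldimethylsilyloxy)-2-methylbut-2-enoate
Product: 40 (E)-4-(tert-butyldimethylsilyloxy)-2-methylbut-2-enoic acid
Conditions: LiOH, THF/MeOH/H2O, rt; then aq. HCl to pH 4
Reagents that add atoms: lithium hydroxide, [Li+].[OH-]
Why: Saponification of the ethyl ester leaves the silyl ether and the thermodynamically preferred E geometry unchanged.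

Step 20
Reactants: 36 (1(10)E,4E,6R,7S,8S)-15-(tert-butyldiphenylsilyloxy)-6-hydroxygermacra-1(10),4,11(13)-trien-12,8-olide; 40 (E)-4-(tert-butyldimethylsilyloxy)-2-methylbut-2-enoic acid
Product: 42 (1(10)E,4E,6R,7R,8S)-15-(tert-butyldiphenylsilyloxy)-6-[(E)-4-(tert-butyldimethylsilyloxy)-2-methylbut-2-enoyloxy]germacra-1(10),4,11(13)-trien-12,8-olide, via mixed anhydride 41 (not isolated)
Conditions: 40, 2,4,6-trichlorobenzoyl chloride, Et3N, toluene, rt; then 36, DMAP, rt
Reagents that add atoms: none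
Why: Yamaguchi esterification activates the hindered α-branched acid as a mixed anhydride that DMAP transfers to the secondary allylic C6 hydroxyl with retention at C6, since the C6–O bond is never broken.

Step 21
Reactants: 42 (1(10)E,4E,6R,7R,8S)-15-(tert-butyldiphenylsilyloxy)-6-[(E)-4-(tert-butyldimethylsilyloxy)-2-methylbut-2-enoyloxy]germacra-1(10),4,11(13)-trien-12,8-olide
Product: 43 (1(10)E,4E,6R,7R,8S)-15-hydroxy-6-[(E)-4-hydroxy-2-methylbut-2-enoyloxy]germacra-1(10),4,11(13)-trien-12,8-olide (CNP0344932.2)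
Conditions: HF·pyridine, pyridine, THF, 0 °C to rt
Reagents that add atoms: none
Why: Fluoride-mediated desilylation in a buffered acidic medium removes both silyl ethers without nucleophilic or basic attack on the α-methylene lactone or the allylic ester.

Compound list
1 | tert-butyl(but-3-yn-1-yloxy)dimethylsilane | C#CCCO[Si](C)(C)C(C)(C)C | starting material
2 | ethylene oxide | C1CO1 | starting material
3 | (E)-[4-(tert-butyldimethylsilyloxy)-2-methylbut-1-en-1-yl]dimethylalane | C[Al](C)/C=C(\C)CCO[Si](C)(C)C(C)(C)C | intermediate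
4 | lithium butyl[(E)-4-(tert-butyldimethylsilyloxy)-2-methylbut-1-en-1-yl]dimethylalanate | [Li+].CCCC[Al-](C)(C)/C=C(\C)CCO[Si](C)(C)C(C)(C)C | intermediate
5 | (E)-6-(tert-butyldimethylsilyloxy)-4-methylhex-3-en-1-ol | OCC/C=C(\C)CCO[Si](C)(C)C(C)(C)C | intermediate
6 | (E)-tert-butyl[(6-chloro-3-methylhex-3-en-1-yl)oxy]dimethylsilane | ClCC/C=C(\C)CCO[Si](C)(C)C(C)(C)C | intermediate
7 | (E)-6-chloro-3-methylhex-3-en-1-ol | ClCC/C=C(\C)CCO | intermediate
8 | (E)-6-chloro-3-methylhex-3-enal | ClCC/C=C(\C)CC=O | intermediate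
9 | (R)-4-benzyloxazolidin-2-one | O=C1N[C@H](Cc2ccccc2)CO1 | starting material
10 | methyl 4-chloro-4-oxobutanoate | COC(=O)CCC(Cl)=O | starting material
11 | N-lithio derivative of 9 | [Li+].O=C1[N-][C@H](Cc2ccccc2)CO1 | intermediate
12 | methyl 4-[(R)-4-benzyl-2-oxooxazolidin-3-yl]-4-oxobutanoate | COC(=O)CCC(=O)N1[C@H](Cc2ccccc2)COC1=O | intermediate
13 | (Z)-dibutylboron enolate of 12 | CCCCB(CCCC)O/C(=C\CC(=O)OC)N1[C@H](Cc2ccccc2)COC1=O | intermediate
14 | methyl (3R,4S,6E)-3-{[(R)-4-benzyl-2-oxooxazolidin-3-yl]carbonyl}-9-chloro-4-hydroxy-6-methylnon-6-enoate (syn aldol adduct) | COC(=O)C[C@H]([C@@H](O)C/C(C)=C/CCCl)C(=O)N1[C@H](Cc2ccccc2)COC1=O | intermediate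
15 | (R)-4-benzyl-3-{(2S,3R)-2-[(E)-5-chloro-2-methylpent-2-en-1-yl]-5-oxotetrahydrofuran-3-carbonyl}oxazolidin-2-one | C1C(=O)O[C@@H](C/C(C)=C/CCCl)[C@@H]1C(=O)N2[C@H](Cc3ccccc3)COC2=O | intermediate
16 | S-ethyl (2S,3R)-2-[(E)-5-chloro-2-methylpent-2-en-1-yl]-5-oxotetrahydrofuran-3-carbothioate | C1C(=O)O[C@@H](C/C(C)=C/CCCl)[C@@H]1C(=O)SCC | intermediate
17 | (2S,3R)-2-[(E)-5-chloro-2-methylpent-2-en-1-yl]-5-oxotetrahydrofuran-3-carbaldehyde | C1C(=O)O[C@@H](C/C(C)=C/CCCl)[C@@H]1C=O | intermediate
18 | 1,3-dithiane | C1CSCSC1 | starting material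
19 | 2-lithio-1,3-dithiane | [Li]C1SCCCS1 | intermediate
20 | lithium alkoxide corresponding to 21 (O–Li in place of O–SiEt3) | [Li+].C1C(=O)O[C@@H](C/C(C)=C/CCCl)[C@@H]1[C@H]([O-])C2SCCCS2 | intermediate
21 | (4R,5S)-5-[(E)-5-chloro-2-methylpent-2-en-1-yl]-4-[(S)-(1,3-dithian-2-yl)(triethylsilyloxy)methyl]dihydrofuran-2(3H)-one | C1C(=O)O[C@@H](C/C(C)=C/CCCl)[C@@H]1[C@H](O[Si](CC)(CC)CC)C2SCCCS2 | intermediate
22 | allyl 2-(diethoxyphosphoryl)acetate | C=CCOC(=O)CP(=O)(OCC)OCC | starting material
23 | sodium salt of 22 | [Na+].C=CCOC(=O)[CH-]P(=O)(OCC)OCC | intermediate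
24 | iodide corresponding to 21 (I in place of Cl) | C1C(=O)O[C@@H](C/C(C)=C/CCI)[C@@H]1[C@H](O[Si](CC)(CC)CC)C2SCCCS2 | intermediate
25 | allyl (E)-2-(diethoxyphosphoryl)-7-{(2S,3R)-3-[(S)-(1,3-dithian-2-yl)(triethylsilyloxy)methyl]-5-oxotetrahydrofuran-2-yl}-6-methylhept-5-enoate (C4 epimers) | C1C(=O)O[C@@H](C/C(C)=C/CCC(P(=O)(OCC)OCC)C(=O)OCC=C)[C@@H]1[C@H](O[Si](CC)(CC)CC)C2SCCCS2 | intermediate
26 | allyl (E)-2-(diethoxyphosphoryl)-6-methyl-7-{(2S,3R)-5-oxo-3-[(S)-2-oxo-1-(triethylsilyloxy)ethyl]tetrahydrofuran-2-yl}hept-5-enoate (C4 epimers) | C1C(=O)O[C@@H](C/C(C)=C/CCC(P(=O)(OCC)OCC)C(=O)OCC=C)[C@@H]1[C@H](O[Si](CC)(CC)CC)C=O | intermediate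
27 | allyl (1(10)E,4E,6R,7R,8S)-6-(triethylsilyloxy)-13-norgermacra-1(10),4-dien-12,8-olid-15-oate | C1C(=O)O[C@H]2C/C(C)=C/CC/C(C(=O)OCC=C)=C\[C@@H](O[Si](CC)(CC)CC)[C@H]12 | intermediate
28 | (1(10)E,4E,6R,7R,8S)-6-(triethylsilyloxy)-13-norgermacra-1(10),4-dien-12,8-olid-15-oic acid | C1C(=O)O[C@H]2C/C(C)=C/CC/C(C(=O)O)=C\[C@@H](O[Si](CC)(CC)CC)[C@H]12 | intermediate
29 | isobutyl carbonic mixed anhydride of 28 | C1C(=O)O[C@H]2C/C(C)=C/CC/C(C(=O)OC(=O)OCC(C)C)=C\[C@@H](O[Si](CC)(CC)CC)[C@H]12 | intermediate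
30 | (1(10)E,4E,6R,7R,8S)-15-hydroxy-6-(triethylsilyloxy)-13-norgermacra-1(10),4-dien-12,8-olide | C1C(=O)O[C@H]2C/C(C)=C/CC/C(CO)=C\[C@@H](O[Si](CC)(CC)CC)[C@H]12 | intermediate
31 | (1(10)E,4E,6R,7R,8S)-15-(tert-butyldiphenylsilyloxy)-6-(triethylsilyloxy)-13-norgermacra-1(10),4-dien-12,8-olide | C1C(=O)O[C@H]2C/C(C)=C/CC/C(CO[Si](c3ccccc3)(c4ccccc4)C(C)(C)C)=C\[C@@H](O[Si](CC)(CC)CC)[C@H]12 | intermediate
32 | lithium enolate of 31 (C11=C12–OLi) | [Li+].C1=C([O-])O[C@H]2C/C(C)=C/CC/C(CO[Si](c3ccccc3)(c4ccccc4)C(C)(C)C)=C\[C@@H](O[Si](CC)(CC)CC)[C@H]12 | intermediate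
33 | 11-(dimethylaminomethyl) derivative of 31 (Mannich base, C11 epimers) | CN(C)CC1C(=O)O[C@H]2C/C(C)=C/CC/C(CO[Si](c3ccccc3)(c4ccccc4)C(C)(C)C)=C\[C@@H](O[Si](CC)(CC)CC)[C@H]12 | intermediate
34 | trimethylammonium iodide derived from 33 | C[N+](C)(C)CC1C(=O)O[C@H]2C/C(C)=C/CC/C(CO[Si](c3ccccc3)(c4ccccc4)C(C)(C)C)=C\[C@@H](O[Si](CC)(CC)CC)[C@H]12.[I-] | intermediate
35 | (1(10)E,4E,6R,7R,8S)-15-(tert-butyldiphenylsilyloxy)-6-(triethylsilyloxy)germacra-1(10),4,11(13)-trien-12,8-olide | C=C1C(=O)O[C@H]2C/C(C)=C/CC/C(CO[Si](c3ccccc3)(c4ccccc4)C(C)(C)C)=C\[C@@H](O[Si](CC)(CC)CC)[C@H]12 | intermediate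
36 | (1(10)E,4E,6R,7S,8S)-15-(tert-butyldiphenylsilyloxy)-6-hydroxygermacra-1(10),4,11(13)-trien-12,8-olide | C=C1C(=O)O[C@H]2C/C(C)=C/CC/C(CO[Si](c3ccccc3)(c4ccccc4)C(C)(C)C)=C\[C@@H](O)[C@H]12 | intermediate
37 | (tert-butyldimethylsilyloxy)acetaldehyde | O=CCO[Si](C)(C)C(C)(C)C | starting material
38 | ethyl 2-(triphenylphosphoranylidene)propanoate | CCOC(=O)C(C)=P(c1ccccc1)(c1ccccc1)c1ccccc1 | starting material
39 | ethyl (E)-4-(tert-butyldimethylsilyloxy)-2-methylbut-2-enoate | CCOC(=O)/C(C)=C/CO[Si](C)(C)C(C)(C)C | intermediate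
40 | (E)-4-(tert-butyldimethylsilyloxy)-2-methylbut-2-enoic acid | OC(=O)/C(C)=C/CO[Si](C)(C)C(C)(C)C | intermediate
41 | mixed anhydride of 40 and 2,4,6-trichlorobenzoic acid | O=C(OC(=O)/C(C)=C/CO[Si](C)(C)C(C)(C)C)c1c(Cl)cc(Cl)cc1Cl | intermediate
42 | (1(10)E,4E,6R,7R,8S)-15-(tert-butyldiphenylsilyloxy)-6-[(E)-4-(tert-butyldimethylsilyloxy)-2-methylbut-2-enoyloxy]germacra-1(10),4,11(13)-trien-12,8-olide | C=C1C(=O)O[C@H]2C/C(C)=C/CC/C(CO[Si](c3ccccc3)(c4ccccc4)C(C)(C)C)=C\[C@@H](OC(=O)/C(C)=C/CO[Si](C)(C)C(C)(C)C)[C@H]12 | intermediate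
43 | (1(10)E,4E,6R,7R,8S)-15-hydroxy-6-[(E)-4-hydroxy-2-methylbut-2-enoyloxy]germacra-1(10),4,11(13)-trien-12,8-olide (CNP0344932.2) | C=C1C(=O)O[C@H]2C/C(C)=C/CC/C(CO)=C\[C@@H](OC(=O)/C(C)=C/CO)[C@H]12 | target

Total step count: 21 (steps 5, 18 and 19 are side branches).
Longest linear sequence: 18 steps (1–4, 6–17, 20, 21) from compound 1.

Steps most likely to fail

Step 12. Transannular strain in the forming ten-membered ring may slow the intramolecular addition so far that intermolecular olefination (cyclic dimers, oligomers) and base-induced epimerisation of the α-silyloxy aldehyde take over. The fallback closes the same C4=C5 bond by ring-closing alkene metathesis instead of carbonyl olefination; it is itself demanding for a trisubstituted enoate in a ten-membered ring. It sets out from aldehyde 17. Addition of vinylmagnesium bromide at −78 °C with Et3SiOTf trapping (same Felkin sense as step 9) would give the allylic silyl ether F1. Alkylation of the sodium salt of tert-butyl diethylphosphonoacetate with F1 (NaI, DMF, 60 °C) would give the phosphonate F2. Olefination of F2 with aqueous formaldehyde and K2CO3 would give the 2-substituted acrylate F3. Ring-closing metathesis of F3 with the second-generation Hoveyda–Grubbs catalyst (toluene, 80 °C, about 1 mM) should give the macrocyclic tert-butyl ester F4, ring strain again favouring the ring-cis alkene. Me3SiOTf and 2,6-lutidine (CH2Cl2, 0 °C, aqueous work-up) would then cleave the tert-butyl ester while the triethylsilyl ether stays, and the route is rejoined at acid 28.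

Step 9. Discrimination between the two ring branches at C7 may be too weak (erosion of Felkin control). The basic nucleophile may also abstract the C7 proton, with β-elimination of the lactone carboxylate, or the lactone may migrate onto the new alkoxide before silylation. The fallback sets C6 by catalyst-controlled ketone reduction instead of substrate-controlled addition. From 17, the same dithiane addition quenched at −78 °C with AcOH would give the epimeric carbinols F5. Parikh–Doering oxidation (SO3·pyridine, DMSO, i-Pr2NEt, 0 °C) would give the 2-acyl-1,3-dithiane F6. Corey–Bakshi–Shibata reduction (the appropriate enantiomer of 2-methyl-CBS-oxazaborolidine, catecholborane, toluene, −78 °C) should deliver the (S)-carbinol F7, the catalyst being chosen according to whether the dithianyl group acts as the large substituent. Et3SiOTf and 2,6-lutidine then return to 21.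

Step 14. Hydride may attack the carbonate carbonyl of the mixed anhydride (returning acid 28) or add in a conjugate fashion to the activated enoate. The fallback passes through the aldehyde oxidation level. From 28, EDC·HCl, EtSH and DMAP (CH2Cl2) would give the thioester F8. Fukuyama reduction (Et3SiH, Pd/C, acetone) would give the enal F9. Luche reduction (NaBH4, CeCl3·7H2O, MeOH, −78 °C) reduces only the aldehyde in the 1,2-sense and returns to 30.

Further compounds
F1 | step 12 | (4R,5S)-5-[(E)-5-chloro-2-methylpent-2-en-1-yl]-4-[(R)-1-(triethylsilyloxy)prop-2-en-1-yl]dihydrofuran-2(3H)-one | C1C(=O)O[C@@H](C/C(C)=C/CCCl)[C@@H]1[C@H](O[Si](CC)(CC)CC)C=C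
F2 | step 12 | tert-butyl (E)-2-(diethoxyphosphoryl)-6-methyl-7-{(2S,3R)-5-oxo-3-[(R)-1-(triethylsilyloxy)prop-2-en-1-yl]tetrahydrofuran-2-yl}hept-5-enoate (C4 epimers) | C1C(=O)O[C@@H](C/C(C)=C/CCC(P(=O)(OCC)OCC)C(=O)OC(C)(C)C)[C@@H]1[C@H](O[Si](CC)(CC)CC)C=C
F3 | step 12 | tert-butyl (E)-6-methyl-2-methylidene-7-{(2S,3R)-5-oxo-3-[(R)-1-(triethylsilyloxy)prop-2-en-1-yl]tetrahydrofuran-2-yl}hept-5-enoate | C1C(=O)O[C@@H](C/C(C)=C/CCC(=C)C(=O)OC(C)(C)C)[C@@H]1[C@H](O[Si](CC)(CC)CC)C=C
F4 | step 12 | tert-butyl (1(10)E,4E,6R,7R,8S)-6-(triethylsilyloxy)-13-norgermacra-1(10),4-dien-12,8-olid-15-oate | C1C(=O)O[C@H]2C/C(C)=C/CC/C(C(=O)OC(C)(C)C)=C\[C@@H](O[Si](CC)(CC)CC)[C@H]12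
F5 | step 9 | (4S,5S)-5-[(E)-5-chloro-2-methylpent-2-en-1-yl]-4-[(1,3-dithian-2-yl)(hydroxy)methyl]dihydrofuran-2(3H)-one (both carbinol epimers) | C1C(=O)O[C@@H](C/C(C)=C/CCCl)[C@@H]1C(O)C2SCCCS2
F6 | step 9 | (4R,5S)-5-[(E)-5-chloro-2-methylpent-2-en-1-yl]-4-(1,3-dithiane-2-carbonyl)dihydrofuran-2(3H)-one | C1C(=O)O[C@@H](C/C(C)=C/CCCl)[C@@H]1C(=O)C2SCCCS2
F7 | step 9 | (4S,5S)-5-[(E)-5-chloro-2-methylpent-2-en-1-yl]-4-[(S)-(1,3-dithian-2-yl)(hydroxy)methyl]dihydrofuran-2(3H)-one | C1C(=O)O[C@@H](C/C(C)=C/CCCl)[C@@H]1[C@H](O)C2SCCCS2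
F8 | step 14 | S-ethyl (1(10)E,4E,6R,7R,8S)-6-(triethylsilyloxy)-13-norgermacra-1(10),4-dien-12,8-olide-15-thioate | C1C(=O)O[C@H]2C/C(C)=C/CC/C(C(=O)SCC)=C\[C@@H](O[Si](CC)(CC)CC)[C@H]12
F9 | step 14 | (1(10)E,4E,6R,7R,8S)-15-oxo-6-(triethylsilyloxy)-13-norgermacra-1(10),4-dien-12,8-olide | C1C(=O)O[C@H]2C/C(C)=C/CC/C(C=O)=C\[C@@H](O[Si](CC)(CC)CC)[C@H]12
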